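**Assumption:** the target has no stereocentres and no E/Z-stereogenic alkenes (both prenyl groups are trisubstituted with gem-dimethyl termini), so it is achiral and no stereocontrol is required.

## Retrosynthetic overview

1. Target 14 ⇐ one-pot basic hydrolysis of ethyl ester/bis-pivalate 13.
2. 13 ⇐ the furan ring, formed last in a single oxidative radical step: the C3–C3a bond by Fe/peroxide cross-dehydrogenative coupling of unprotected 2-prenylresorcinol 5 with aroylacetate 12, then O1–C2 closure by cyclodehydration. Both prenyl groups are already in place.
3. 12 ⇐ Roskamp homologation of aldehyde 10 ⇐ resorcinol (formylation, C5 prenylation, pivaloylation).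
4. 5 ⇐ resorcinol via bis-MOM ether, C2 ortho-lithiation/prenylation, deprotection.
5. Ring order: both benzene rings come intact from resorcinol; the furan is the only ring constructed (step 8).

## Route

**Step 1**
Reactants: 1, resorcinol
Product: 2, 1,3-bis(methoxymethoxy)benzene
Conditions: MOMCl, i-Pr2NEt, CH2Cl2, 0 °C → rt
Reagents that add atoms: chloromethyl methyl ether, COCCl
Why: O-alkylation of both phenols (MOM protection); the MOM ethers then serve as directing groups for ortho-metalation.

**Step 2**
Reactants: 2; 3, prenyl bromide (1-bromo-3-methylbut-2-ene)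
Product: 4, 1,3-bis(methoxymethoxy)-2-(3-methylbut-2-en-1-yl)benzene
Conditions: n-BuLi, THF, 0 °C → rt; CuI, −40 °C; then 3, → rt
Reagents that add atoms: prenyl bromide (3), CC(C)=CCBr
Why: Directed ortho-metalation removes the C2–H flanked by two OMOM groups exclusively; the aryl copper species alkylates prenyl bromide at the primary carbon (SN2, not SN2′), giving the linear prenyl group.

**Step 3**
Reactants: 4
Product: 5, 2-(3-methylbut-2-en-1-yl)benzene-1,3-diol (2-prenylresorcinol)
Conditions: 2 M HCl, MeOH, rt → 40 °C
Reagents that add atoms: none
Why: Acid-catalysed acetal methanolysis (MOM removal) under mild conditions, so the o-prenylphenol is not cyclised to a chroman.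

**Step 4**
Reactants: 1, resorcinol; 6, N,N-dimethylformamide
Product: 7, 2,4-dihydroxybenzaldehyde
Conditions: POCl3, DMF, MeCN, −15 °C → rt; then H2O, 50 °C
Reagents that add atoms: DMF (6), CN(C)C=O (formyl carbon); water, O (aldehyde oxygen, from iminium hydrolysis)
Why: Vilsmeier–Haack formylation at C4 (para to one OH, ortho to the other), the most nucleophilic unhindered position of resorcinol.

**Step 5**
Reactants: 7; 8, 2-methylbut-3-en-2-ol
Product: 9, 2,4-dihydroxy-5-(3-methylbut-2-en-1-yl)benzaldehyde
Conditions: BF3·OEt2, dioxane, rt; chromatographic removal of the minor 3-prenyl isomer (expect ~30%)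
Reagents that add atoms: 2-methylbut-3-en-2-ol (8), C=CC(C)(C)O
Why: Friedel–Crafts nuclear prenylation: the dimethylallyl cation attacks through its primary terminus at C5, the least hindered activated site (ortho to 4-OH, para to 2-OH).

**Step 6**
Reactants: 9
Product: 10, 2,4-bis(pivaloyloxy)-5-(3-methylbut-2-en-1-yl)benzaldehyde
Conditions: PivCl, Et3N, DMAP (cat.), CH2Cl2, 0 °C → rt
Reagents that add atoms: pivaloyl chloride, CC(C)(C)C(Cl)=O
Why: DMAP-catalysed esterification; pivalates tolerate Lewis acid, peroxide and heat, make ring B hard to oxidise, leave no free OH next to the ring-B prenyl, and come off in the final saponification.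

**Step 7**
Reactants: 10; 11, ethyl diazoacetate
Product: 12, ethyl 3-[2,4-bis(pivaloyloxy)-5-(3-methylbut-2-en-1-yl)phenyl]-3-oxopropanoate
Conditions: N2CHCO2Et, SnCl2 (10 mol%) or NbCl5 (5 mol%), CH2Cl2, rt
Reagents that add atoms: ethyl diazoacetate (11), CCOC(=O)C=[N+]=[N-]
Why: Roskamp homologation: Lewis-acid-promoted addition of the diazo ester to the aldehyde, then 1,2-hydride shift with loss of N2 gives the β-keto ester; the acyloxy groups suppress competing aryl migration, and no base is used, so the aryl esters survive.

**Step 8 (key step)**
Reactants: 12; 5, 2-prenylresorcinol (1.5 equiv)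
Product: 13, ethyl 2-[2,4-bis(pivaloyloxy)-5-(3-methylbut-2-en-1-yl)phenyl]-6-hydroxy-7-(3-methylbut-2-en-1-yl)-1-benzofuran-3-carboxylate
Conditions: FeCl3·6H2O (10 mol%), (t-BuO)2 (2 equiv), ClCH2CH2Cl, 100 °C, sealed tube, Ar
Reagents that add atoms: none (both reactants are numbered; the peroxide only removes 2 H)
Why: Iron-catalysed radical cross-dehydrogenative coupling/annulation of a phenol with a β-keto ester: Fe/t-BuO• generates the electrophilic iron-bound α-radical of 12, which attacks C4 of 5 (ortho to one OH, para to the other; C4 and C6 are equivalent by symmetry) to form the C3–C3a bond, and the adjacent OH then condenses onto the aryl ketone under Fe(III) Lewis acid to close the furan. The prenyl groups are expected to survive because the resorcinol ring and its O–H react far faster with the oxidant and the electrophilic radical than an isolated trisubstituted alkene or its allylic C–H; excess 5 suppresses a second annulation at C5.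

**Step 9**
Reactants: 13
Product: 14, erythribyssin F, 2-[2,4-dihydroxy-5-(3-methylbut-2-en-1-yl)phenyl]-6-hydroxy-7-(3-methylbut-2-en-1-yl)-1-benzofuran-3-carboxylic acid
Conditions: KOH, degassed MeOH/THF/H2O, 60 °C; then 0 °C, citric acid to pH ≈ 3–4, extract cold, no heating
Reagents that add atoms: hydroxide/water, O (carboxylic acid OH)
Why: Saponification cleaves both aryl pivalates and the ethyl ester in one operation (any transient coumestan lactone from the 2′-phenoxide is also opened by hydroxide); buffered cold acidification releases the acid without lactonisation or prenyl–phenol cyclisation.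

## Compound list

1 | resorcinol | Oc1cccc(O)c1 | starting material
2 | 1,3-bis(methoxymethoxy)benzene | COCOc1cccc(OCOC)c1 | intermediate
3 | prenyl bromide | CC(C)=CCBr | starting material
4 | 1,3-bis(methoxymethoxy)-2-prenylbenzene | COCOc1cccc(OCOC)c1CC=C(C)C | intermediate
5 | 2-prenylresorcinol | CC(C)=CCc1c(O)cccc1O | intermediate
6 | N,N-dimethylformamide | CN(C)C=O | starting material (C1 source)
7 | 2,4-dihydroxybenzaldehyde | O=Cc1ccc(O)cc1O | intermediate
8 | 2-methylbut-3-en-2-ol | C=CC(C)(C)O | starting material
9 | 2,4-dihydroxy-5-prenylbenzaldehyde | O=Cc1cc(CC=C(C)C)c(O)cc1O | intermediate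
10 | 2,4-bis(pivaloyloxy)-5-prenylbenzaldehyde | O=Cc1cc(CC=C(C)C)c(OC(=O)C(C)(C)C)cc1OC(=O)C(C)(C)C | intermediate
11 | ethyl diazoacetate | CCOC(=O)C=[N+]=[N-] | starting material
12 | ethyl 3-[2,4-bis(pivaloyloxy)-5-prenylphenyl]-3-oxopropanoate | CCOC(=O)CC(=O)c1cc(CC=C(C)C)c(OC(=O)C(C)(C)C)cc1OC(=O)C(C)(C)C | intermediate
13 | ethyl 2-[2,4-bis(pivaloyloxy)-5-prenylphenyl]-6-hydroxy-7-prenylbenzofuran-3-carboxylate | CCOC(=O)c1c(-c2cc(CC=C(C)C)c(OC(=O)C(C)(C)C)cc2OC(=O)C(C)(C)C)oc2c(CC=C(C)C)c(O)ccc12 | intermediate
14 | erythribyssin F | CC(C)=CCc1cc(-c2oc3c(CC=C(C)C)c(O)ccc3c2C(=O)O)c(O)cc1O | target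

## Summary

Total steps: 9 (convergent). Longest linear sequence: 6 steps (1 → 7 → 9 → 10 → 12 → 13 → 14); the second branch (1 → 2 → 4 → 5) is 3 steps.

Three steps most likely to fail, each with a fallback:

1. **Step 8 (radical annulation with free prenyl groups and a free resorcinol).** Risks are allylic H-abstraction or radical addition at the prenyl alkenes, Fe/HCl-induced chroman formation from the o-prenylphenol, and over-oxidation or double annulation. Fallback: run the same Fe/peroxide annulation on bromine surrogates (2-bromoresorcinol and the 5-bromo analogue of 12, both from resorcinol), then install both prenyl groups late by a double Pd-catalysed Stille coupling with tributyl(prenyl)stannane before the saponification.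

2. **Step 5 (direct C5 prenylation; low yield, 3-prenyl and chroman by-products).** Fallback: brominate 7 at C5 (Br2/AcOH), pivaloylate, and introduce the prenyl group regiospecifically by Pd-catalysed cross-coupling with a prenyl stannane.

3. **Step 7 (Roskamp homologation of a hindered, oxygenated aromatic aldehyde; possible aryl migration or alkene interference).** Fallback: build the β-keto ester by Claisen condensation instead. Acetylate resorcinol to 2,4-dihydroxyacetophenone, prenylate at C5, protect as the bis-MOM ether, and treat with NaH/dimethyl carbonate; this requires an additional mild-acid MOM removal before the final saponification.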